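Retrosynthetic cuts: the eight aryl methyl ether O–C bonds; the C6–C(vinyl) bond of the stilbene on the styryl-bearing dihydrobenzofuran (unprimed locants; Heck reaction of a C6 triflate); the C3–C6' bond to the second dihydrobenzofuran (primed locants; decarboxylative arylation of a C3 acid by a C6' bromide); the C2'–C3' bond (carbene C–H insertion); and the C3–C3a bond, which leads back to a flavanone.
Enabling feature: in the unprimed ring system (O1, C2, C3, C3a, C4 to C7, C7a) the atoms O1, C2 with its 4-hydroxyphenyl group, C7a and C3a with the oxygen on C4 are O1, C2, C8a, C4a and the C5 oxygen of (S)-naringenin. The pyranone ring of naringenin holds one carbon more (C4); shifting C4a from C4 to C3 contracts that ring and leaves C4 as a carboxyl group on C3, the handle for the C3–C6' bond.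
Forward order: protected naringenin is ring-contracted (furan ring of the unprimed system first) and saponified; separately the primed furan ring is closed on a 4-bromo-2,6-dioxygenated benzophenone by dirhodium carbene insertion; the fragments are joined at C3–C6'; the benzyl ether becomes the triflate, the styrene is attached and the methyl ethers are cleaved.
Stereochemistry: C2 comes from (S)-naringenin; C3 is placed trans to the C2 aryl group, first by the stereospecific shift and finally by capture of the C3 radical anti to that group; C3' is set by the chiral dirhodium catalyst and C2' by acid equilibration to the trans ring; the E-alkene follows from syn β-hydride elimination.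

Key step: step 3

Assumption: one enantiomer of Rh2(PTAD)4 is taken, by analogy with simpler 2-(benzyloxy)benzophenone hydrazones, to give the 3S centre in the insertion product of step 10; that enantiomer is chosen by trial.

Step 1
Reactants: 1 (S)-naringenin [(2S)-5,7-dihydroxy-2-(4-hydroxyphenyl)chroman-4-one]
Product: 2 (2S)-7-benzyloxy-5-hydroxy-2-(4-hydroxyphenyl)chroman-4-one
Conditions: BnOH, PPh3, DIAD, THF, 0 °C to rt
Reagents that add atoms: benzyl alcohol, OCc1ccccc1
Why: Mitsunobu etherification picks the most acidic, non-chelated 7-OH (para to the acyl carbon) and runs without base, so the C2 stereocentre is not exposed to retro-oxa-Michael opening to the chalcone.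

Step 2
Reactants: 2 (2S)-7-benzyloxy-5-hydroxy-2-(4-hydroxyphenyl)chroman-4-one
Product: 3 (2S)-7-benzyloxy-5-methoxy-2-(4-methoxyphenyl)chroman-4-one
Conditions: MeI (excess), Ag2O, DMF, rt, dark
Reagents that add atoms: iodomethane, CI
Why: Purdie methylation (Williamson ether synthesis on silver oxide) alkylates the free 4'-OH and, more slowly, the hydrogen-bonded 5-OH under nearly neutral conditions, so C3 is not enolised and the flavanone should neither open to the chalcone nor racemise.

Step 3
Reactants: 3 (2S)-7-benzyloxy-5-methoxy-2-(4-methoxyphenyl)chroman-4-one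
Product: 6 methyl (2S,3S)-6-benzyloxy-4-methoxy-2-(4-methoxyphenyl)-2,3-dihydrobenzofuran-3-carboxylate, via enol ether 4 (not isolated), via iodanyl ketal 5 (not isolated)
Conditions: PhI(OAc)2 (1.1 equiv), conc. H2SO4 (cat.), HC(OMe)3, rt; aq. NaHCO3
Reagents that add atoms: trimethyl orthoformate, COC(OC)OC; water, O
Why: Acid and trimethyl orthoformate turn ketone 3 into its dimethyl ketal and enol ether 4, whose C3 attacks the trivalent iodine of PhI(OAc)2 on the face anti to the C2 aryl group to give the trans α-iodanyl ketal 5. The equatorial C3–I bond of 5 is antiperiplanar to C4–C4a, so the electron-rich ring-A carbon C4a shifts from C4 to C3 as iodobenzene departs, and the dimethoxycarbenium ion left at the former C4 is hydrolysed to the methyl ester on work-up. The closest known reaction type is the oxidative 1,2-aryl rearrangement of aryl ketone ketals by hypervalent iodine or Tl(NO3)3, which is established for flavanones. The furan ring (O1, C2, C3, C3a, C7a) closes by ring contraction, not by cyclisation of a chain: the ipso carbon bridges C4 and C3 in a phenonium-like three-membered transition state while C4–C4a breaks. The new C3 centre is under substrate control, since iodine enters anti to the C2 aryl group and the shift inverts C3, which places the ester trans to the aryl (2S,3S), the arrangement also preferred at equilibrium, while C2 takes no part and keeps the naringenin configuration. The step needs migration of ring A to outrun both the C2-aryl shift that would give an isoflavone and elimination to the flavone; the diequatorial 2-aryl/3-iodanyl geometry and the three oxygen donors ortho and para to C4a secure this, and only a slight excess of oxidant is used so that the electron-rich product ring is spared.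

Step 4
Reactants: 6 methyl (2S,3S)-6-benzyloxy-4-methoxy-2-(4-methoxyphenyl)-2,3-dihydrobenzofuran-3-carboxylate
Product: 7 (2S,3S)-6-benzyloxy-4-methoxy-2-(4-methoxyphenyl)-2,3-dihydrobenzofuran-3-carboxylic acid
Conditions: LiOH, THF/MeOH/H2O, rt; then 1 M HCl
Reagents that add atoms: lithium hydroxide, [Li+].[OH-]
Why: Saponification (BAc2 ester hydrolysis); the trans acid is the stable epimer so enolisation at C3 does no harm, and C2 is safe because ring opening of the enolate would be the reverse of a 5-endo-trig closure.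

Step 5
Reactants: 8 4-bromo-2,6-dimethoxybenzaldehyde
Product: 9 4-bromo-2-hydroxy-6-methoxybenzaldehyde
Conditions: BCl3 (1.1 equiv), CH2Cl2, −78 to 0 °C; then H2O
Reagents that add atoms: none
Why: Chelation-controlled Lewis acid ether cleavage: BCl3 bridges the aldehyde oxygen and one ortho methoxy group, chloride removes that methyl group, and the chelated aryloxyborane so formed protects the second methoxy group from cleavage.

Step 6
Reactants: 9 4-bromo-2-hydroxy-6-methoxybenzaldehyde; 10 2,4-dimethoxybenzyl alcohol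
Product: 11 4-bromo-2-[(2,4-dimethoxybenzyl)oxy]-6-methoxybenzaldehyde
Conditions: PPh3, DIAD, THF, 0 °C to rt
Reagents that add atoms: none
Why: Mitsunobu etherification of the acidic salicylaldehyde phenol with the primary benzylic alcohol gives the aryl benzyl ether without recourse to the unstable 2,4-dimethoxybenzyl chloride.

Step 7
Reactants: 11 4-bromo-2-[(2,4-dimethoxybenzyl)oxy]-6-methoxybenzaldehyde; 12 1-bromo-3,5-dimethoxybenzene
Product: 14 {4-bromo-2-[(2,4-dimethoxybenzyl)oxy]-6-methoxyphenyl}(3,5-dimethoxyphenyl)methanol (racemic), via arylmagnesium bromide 13 (not isolated)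
Conditions: 12, Mg, I2 (cat.), THF, 50 °C; then 11, THF, 0 °C; sat. aq. NH4Cl
Reagents that add atoms: none
Why: Grignard 1,2-addition to the aldehyde; the aryl bromide of 11 does not exchange with an arylmagnesium halide at 0 °C, and the new carbinol centre is removed in the next step, so its configuration does not matter.

Step 8
Reactants: 14 {4-bromo-2-[(2,4-dimethoxybenzyl)oxy]-6-methoxyphenyl}(3,5-dimethoxyphenyl)methanol
Product: 15 {4-bromo-2-[(2,4-dimethoxybenzyl)oxy]-6-methoxyphenyl}(3,5-dimethoxyphenyl)methanone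
Conditions: Dess–Martin periodinane, CH2Cl2, rt
Reagents that add atoms: none
Why: Dess–Martin oxidation of the diarylmethanol to the benzophenone runs under near-neutral conditions that the acid-sensitive benzyl ether and the aryl bromide tolerate.

Step 9
Reactants: 15 {4-bromo-2-[(2,4-dimethoxybenzyl)oxy]-6-methoxyphenyl}(3,5-dimethoxyphenyl)methanone
Product: 16 hydrazone of 15, [{4-bromo-2-[(2,4-dimethoxybenzyl)oxy]-6-methoxyphenyl}(3,5-dimethoxyphenyl)methylidene]hydrazine (E/Z mixture)
Conditions: N2H4·H2O (excess), AcOH (cat.), n-BuOH, 110 °C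
Reagents that add atoms: hydrazine, NN
Why: Hydrazone condensation; a large excess of hydrazine with acid catalysis at elevated temperature drives addition to the doubly ortho-substituted ketone and suppresses azine formation.

Step 10
Reactants: 16 hydrazone of 15
Product: 18 (2R,3S)-6-bromo-2-(2,4-dimethoxyphenyl)-3-(3,5-dimethoxyphenyl)-4-methoxy-2,3-dihydrobenzofuran (cis), via diazo compound 17 (not isolated)
Conditions: MnO2, CH2Cl2, 0 °C; then Rh2(PTAD)4 (1 mol %, enantiomer chosen for the 3S configuration), 0 °C to rt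
Reagents that add atoms: none
Why: MnO2 dehydrogenates the hydrazone to diaryldiazomethane 17, whose donor/donor dirhodium carbene undergoes 1,5 C–H insertion into the doubly activated benzylic C–H bond of the ortho benzyl ether (favoured over the methyl C–H bonds of the other ortho ether) to close the furan ring; the chiral carboxylate ligands of Rh2(PTAD)4 set C3' (catalyst control) and the concerted insertion places the two aryl groups cis.

Step 11
Reactants: 18 (2R,3S)-6-bromo-2-(2,4-dimethoxyphenyl)-3-(3,5-dimethoxyphenyl)-4-methoxy-2,3-dihydrobenzofuran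
Product: 19 (2S,3S)-6-bromo-2-(2,4-dimethoxyphenyl)-3-(3,5-dimethoxyphenyl)-4-methoxy-2,3-dihydrobenzofuran (trans)
Conditions: CF3CO2H, CH2Cl2, 0 °C to rt
Reagents that add atoms: none
Why: Acid-mediated epimerisation: reversible ionisation of the C2'–O1' bond to the 2,4-dimethoxybenzyl cation and reclosure by the phenol lead to the more stable trans ring, so C2' is set under thermodynamic control by the untouched C3' centre.

Step 12
Reactants: 7 (2S,3S)-6-benzyloxy-4-methoxy-2-(4-methoxyphenyl)-2,3-dihydrobenzofuran-3-carboxylic acid; 19 (2S,3S)-6-bromo-2-(2,4-dimethoxyphenyl)-3-(3,5-dimethoxyphenyl)-4-methoxy-2,3-dihydrobenzofuran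
Product: 20 (2S,3S)-6-benzyloxy-3-[(2S,3S)-2-(2,4-dimethoxyphenyl)-3-(3,5-dimethoxyphenyl)-4-methoxy-2,3-dihydrobenzofuran-6-yl]-4-methoxy-2-(4-methoxyphenyl)-2,3-dihydrobenzofuran
Conditions: NiCl2(dme) (10 mol %), dtbbpy (15 mol %), [Ir(dF(CF3)ppy)2(dtbbpy)]PF6 (2 mol %), Cs2CO3, DMF, blue LEDs, rt
Reagents that add atoms: none
Why: Nickel/photoredox decarboxylative arylation: the excited iridium photocatalyst oxidises the caesium carboxylate of 7, loss of CO2 gives the planar benzylic C3 radical, and the aryl–nickel species formed from bromide 19 captures it on the face away from the C2 aryl group before reductive elimination, so the new C3–C6' bond stands trans to that group (substrate control).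

Step 13
Reactants: 20 benzyl ether from step 12
Product: 21 (2S,3S)-3-[(2S,3S)-2-(2,4-dimethoxyphenyl)-3-(3,5-dimethoxyphenyl)-4-methoxy-2,3-dihydrobenzofuran-6-yl]-4-methoxy-2-(4-methoxyphenyl)-2,3-dihydrobenzofuran-6-ol
Conditions: H2 (1 atm), Pd/C (10 wt %), EtOAc, rt
Reagents that add atoms: none
Why: Catalytic hydrogenolysis cleaves the unhindered primary benzyl aryl ether much faster than the secondary, ring-bound benzylic C–O bonds of the two dihydrofurans, and is stopped after uptake of one equivalent of hydrogen.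

Step 14
Reactants: 21 phenol from step 13
Product: 22 (2S,3S)-3-[(2S,3S)-2-(2,4-dimethoxyphenyl)-3-(3,5-dimethoxyphenyl)-4-methoxy-2,3-dihydrobenzofuran-6-yl]-4-methoxy-2-(4-methoxyphenyl)-2,3-dihydrobenzofuran-6-yl trifluoromethanesulfonate
Conditions: PhNTf2, Et3N, DMAP (cat.), CH2Cl2, rt
Reagents that add atoms: N-phenylbis(trifluoromethanesulfonimide), O=S(=O)(N(c1ccccc1)S(=O)(=O)C(F)(F)F)C(F)(F)F
Why: O-Sulfonylation of the phenol with the mild triflyl donor turns the C6 oxygen into a leaving group for cross-coupling.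

Step 15
Reactants: 22 aryl triflate from step 14; 23 4-methoxystyrene
Product: 24 (2S,3S)-3-[(2S,3S)-2-(2,4-dimethoxyphenyl)-3-(3,5-dimethoxyphenyl)-4-methoxy-2,3-dihydrobenzofuran-6-yl]-4-methoxy-2-(4-methoxyphenyl)-6-[(E)-2-(4-methoxyphenyl)ethenyl]-2,3-dihydrobenzofuran (octamethyl ether of the target)
Conditions: PdCl2(PPh3)2 (5 mol %), LiCl, Et3N, DMF, 100 °C
Reagents that add atoms: none
Why: Mizoroki–Heck reaction: oxidative addition of the aryl triflate to zerovalent palladium, chloride-promoted neutral pathway for arylation at the terminal carbon of the styrene and syn β-hydride elimination should give the E-stilbene.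

Step 16
Reactants: 24 octamethyl ether of the target
Product: 25 (2S,3S)-3-[(2S,3S)-2-(2,4-dihydroxyphenyl)-3-(3,5-dihydroxyphenyl)-4-hydroxy-2,3-dihydrobenzofuran-6-yl]-2-(4-hydroxyphenyl)-6-[(E)-2-(4-hydroxyphenyl)ethenyl]-2,3-dihydrobenzofuran-4-ol (CNP0118407.1)
Conditions: BBr3 (excess), CH2Cl2, −78 °C to rt; then H2O
Reagents that add atoms: none
Why: BBr3 ether cleavage (Lewis acid complexation, bromide attack at methyl, hydrolysis of the aryl borates) frees all eight phenols, and any reversible opening of the benzylic C2–O bonds should reclose to the trans rings fixed by C3 and C3'.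

Compound list
1 | (S)-naringenin | O=C1C[C@@H](c2ccc(O)cc2)Oc2cc(O)cc(O)c21 | starting material
2 | (2S)-7-benzyloxy-5-hydroxy-2-(4-hydroxyphenyl)chroman-4-one | O=C1C[C@@H](c2ccc(O)cc2)Oc2cc(OCc3ccccc3)cc(O)c21 | intermediate
3 | (2S)-7-benzyloxy-5-methoxy-2-(4-methoxyphenyl)chroman-4-one | COc1cc(OCc2ccccc2)cc2c1C(=O)C[C@@H](c1ccc(OC)cc1)O2 | intermediate
4 | (2S)-7-benzyloxy-4,5-dimethoxy-2-(4-methoxyphenyl)-2H-chromene (enol ether) | COC1=C[C@@H](c2ccc(OC)cc2)Oc2cc(OCc3ccccc3)cc(OC)c21 | intermediate
5 | (2R,3R)-3-[acetoxy(phenyl)-λ3-iodanyl]-7-benzyloxy-4,4,5-trimethoxy-2-(4-methoxyphenyl)chromane (iodine trans to the 2-aryl group) | COc1cc(OCc2ccccc2)cc2c1C(OC)(OC)[C@H](I(OC(C)=O)c1ccccc1)[C@@H](c1ccc(OC)cc1)O2 | intermediate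
6 | methyl (2S,3S)-6-benzyloxy-4-methoxy-2-(4-methoxyphenyl)-2,3-dihydrobenzofuran-3-carboxylate | c1ccccc1COc2cc(OC)c3c(c2)O[C@H](c2ccc(OC)cc2)[C@H]3C(=O)OC | intermediate
7 | (2S,3S)-6-benzyloxy-4-methoxy-2-(4-methoxyphenyl)-2,3-dihydrobenzofuran-3-carboxylic acid | c1ccccc1COc2cc(OC)c3c(c2)O[C@H](c2ccc(OC)cc2)[C@H]3C(=O)O | intermediate
8 | 4-bromo-2,6-dimethoxybenzaldehyde | O=Cc1c(OC)cc(Br)cc1OC | starting material
9 | 4-bromo-2-hydroxy-6-methoxybenzaldehyde | O=Cc1c(O)cc(Br)cc1OC | intermediate
10 | 2,4-dimethoxybenzyl alcohol | OCc1ccc(OC)cc1OC | starting material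
11 | 4-bromo-2-[(2,4-dimethoxybenzyl)oxy]-6-methoxybenzaldehyde | O=Cc1c(OC)cc(Br)cc1OCc1ccc(OC)cc1OC | intermediate
12 | 1-bromo-3,5-dimethoxybenzene | COc1cc(Br)cc(OC)c1 | starting material
13 | (3,5-dimethoxyphenyl)magnesium bromide | COc1cc([Mg]Br)cc(OC)c1 | intermediate
14 | {4-bromo-2-[(2,4-dimethoxybenzyl)oxy]-6-methoxyphenyl}(3,5-dimethoxyphenyl)methanol (racemic) | OC(c1cc(OC)cc(OC)c1)c1c(OC)cc(Br)cc1OCc1ccc(OC)cc1OC | intermediate
15 | {4-bromo-2-[(2,4-dimethoxybenzyl)oxy]-6-methoxyphenyl}(3,5-dimethoxyphenyl)methanone | O=C(c1cc(OC)cc(OC)c1)c1c(OC)cc(Br)cc1OCc1ccc(OC)cc1OC | intermediate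
16 | hydrazone of 15 (E/Z mixture) | NN=C(c1cc(OC)cc(OC)c1)c1c(OC)cc(Br)cc1OCc1ccc(OC)cc1OC | intermediate
17 | {4-bromo-2-[(2,4-dimethoxybenzyl)oxy]-6-methoxyphenyl}(3,5-dimethoxyphenyl)diazomethane | [N-]=[N+]=C(c1cc(OC)cc(OC)c1)c1c(OC)cc(Br)cc1OCc1ccc(OC)cc1OC | intermediate
18 | (2R,3S)-6-bromo-2-(2,4-dimethoxyphenyl)-3-(3,5-dimethoxyphenyl)-4-methoxy-2,3-dihydrobenzofuran (cis) | Brc1cc(OC)c2c(c1)O[C@@H](c1ccc(OC)cc1OC)[C@H]2c1cc(OC)cc(OC)c1 | intermediate
19 | (2S,3S)-6-bromo-2-(2,4-dimethoxyphenyl)-3-(3,5-dimethoxyphenyl)-4-methoxy-2,3-dihydrobenzofuran (trans) | Brc1cc(OC)c2c(c1)O[C@H](c1ccc(OC)cc1OC)[C@H]2c1cc(OC)cc(OC)c1 | intermediate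
20 | (2S,3S)-6-benzyloxy-3-[(2S,3S)-2-(2,4-dimethoxyphenyl)-3-(3,5-dimethoxyphenyl)-4-methoxy-2,3-dihydrobenzofuran-6-yl]-4-methoxy-2-(4-methoxyphenyl)-2,3-dihydrobenzofuran | c1ccccc1COc2cc(OC)c3c(c2)O[C@H](c2ccc(OC)cc2)[C@H]3c2cc(OC)c3c(c2)O[C@H](c2ccc(OC)cc2OC)[C@H]3c2cc(OC)cc(OC)c2 | intermediate
21 | 6-hydroxy analogue of 20 (phenol) | Oc1cc(OC)c2c(c1)O[C@H](c1ccc(OC)cc1)[C@H]2c1cc(OC)c2c(c1)O[C@H](c1ccc(OC)cc1OC)[C@H]2c1cc(OC)cc(OC)c1 | intermediate
22 | 6-trifluoromethanesulfonate of 21 | O=S(=O)(Oc1cc(OC)c2c(c1)O[C@H](c1ccc(OC)cc1)[C@H]2c1cc(OC)c2c(c1)O[C@H](c1ccc(OC)cc1OC)[C@H]2c1cc(OC)cc(OC)c1)C(F)(F)F | intermediate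
23 | 4-methoxystyrene | COc1ccc(C=C)cc1 | starting material
24 | octamethyl ether of the target, 6-[(E)-2-(4-methoxyphenyl)ethenyl] compound | COc1ccc(/C=C/c2cc(OC)c3c(c2)O[C@H](c2ccc(OC)cc2)[C@H]3c2cc(OC)c3c(c2)O[C@H](c2ccc(OC)cc2OC)[C@H]3c2cc(OC)cc(OC)c2)cc1 | intermediate
25 | CNP0118407.1, (2S,3S,2'S,3'S) octaphenol | Oc1ccc(/C=C/c2cc(O)c3c(c2)O[C@H](c2ccc(O)cc2)[C@H]3c2cc(O)c3c(c2)O[C@H](c2ccc(O)cc2O)[C@H]3c2cc(O)cc(O)c2)cc1 | target

Total step count: 16. Longest linear sequence: 12 steps (8 to 25 through steps 5 to 16); the naringenin branch contributes steps 1 to 4.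

Steps most likely to fail

Step 10. The diazo compound may form sluggishly at the doubly ortho-substituted carbon, and the carbene, twisted out of conjugation by its two ortho substituents, may insert with poor facial selectivity, attack the ortho methoxy C–H bonds, or dimerise to the azine. The fallback sets out from ketone 15 and comes back at 19. LiTMP (THF, −78 to 0 °C) removes a proton from the benzylic OCH2 group, and the carbanion adds 5-exo to the ketone to give the 3-hydroxy-2,3-dihydrobenzofuran F1. Et3SiH in CF3CO2H dehydrates it to the 2,3-diarylbenzofuran F2 and reduces this by C3 protonation and hydride delivery to C2 (ionic hydrogenation) to the racemic trans bromide F3. Preparative chromatography on a chiral stationary phase then gives 19. The C2'–C3' bond is thus made by polar instead of carbene chemistry, and the absolute configuration comes from resolution.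

Step 12. The electron-rich benzylic radical may be over-oxidised to the cation and lose the C2 proton (aromatisation of the furan ring), or capture by the hindered aryl–nickel species may be slow, which leads to protodecarboxylation. The fallback sets out from 7 and 19 and comes back at 20. Acid 7 is converted (N-hydroxyphthalimide, DIC, DMAP, CH2Cl2) into the redox-active ester F4, and bromide 19 (n-BuLi, THF, −78 °C; then ZnCl2) into the arylzinc chloride F5. NiCl2(dme) and dtbbpy in THF/DMF at rt then join the two by reductive fragmentation of the ester (decarboxylative Negishi-type arylation). This generates the same C3 radical without a photo-oxidant and should show the same trans preference.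

Step 16. The Lewis acid may attack the electron-rich stilbene (protonation or bromoboration, then Friedel–Crafts cyclisation onto a neighbouring resorcinol ring), and cleavage of eight ethers may stay incomplete. The fallback sets out from triflate 22 and comes back at 25; the ethers are cleaved before the alkene exists. BBr3 (CH2Cl2, −78 °C to rt), which an aryl triflate survives, gives the heptaphenol triflate F6, and Ac2O in pyridine gives the heptaacetate triflate F7. Heck coupling with 4-acetoxystyrene (PdCl2(PPh3)2, LiCl, Et3N, DMF, 100 °C) gives the octaacetate F8, and K2CO3 in MeOH at 0 °C removes the acetates to give 25.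

Further compounds
F1 | step 10 | 6-bromo-2-(2,4-dimethoxyphenyl)-3-(3,5-dimethoxyphenyl)-4-methoxy-2,3-dihydrobenzofuran-3-ol (racemic diastereomer mixture) | OC1(c2cc(OC)cc(OC)c2)c2c(OC)cc(Br)cc2OC1c1ccc(OC)cc1OC
F2 | step 10 | 6-bromo-2-(2,4-dimethoxyphenyl)-3-(3,5-dimethoxyphenyl)-4-methoxybenzofuran | COc1ccc(-c2oc3cc(Br)cc(OC)c3c2-c2cc(OC)cc(OC)c2)c(OC)c1
F3 | step 10 | racemic trans-6-bromo-2-(2,4-dimethoxyphenyl)-3-(3,5-dimethoxyphenyl)-4-methoxy-2,3-dihydrobenzofuran | Brc1cc(OC)c2c(c1)O[C@H](c1ccc(OC)cc1OC)[C@H]2c1cc(OC)cc(OC)c1.Brc1cc(OC)c2c(c1)O[C@@H](c1ccc(OC)cc1OC)[C@@H]2c1cc(OC)cc(OC)c1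
F4 | step 12 | 1,3-dioxoisoindolin-2-yl (2S,3S)-6-benzyloxy-4-methoxy-2-(4-methoxyphenyl)-2,3-dihydrobenzofuran-3-carboxylate | c1ccccc1COc2cc(OC)c3c(c2)O[C@H](c2ccc(OC)cc2)[C@H]3C(=O)ON2C(=O)c3ccccc3C2=O
F5 | step 12 | [(2S,3S)-2-(2,4-dimethoxyphenyl)-3-(3,5-dimethoxyphenyl)-4-methoxy-2,3-dihydrobenzofuran-6-yl]zinc chloride | Cl[Zn]c1cc(OC)c2c(c1)O[C@H](c1ccc(OC)cc1OC)[C@H]2c1cc(OC)cc(OC)c1
F6 | step 16 | heptaphenol triflate, (2S,3S)-3-[(2S,3S)-2-(2,4-dihydroxyphenyl)-3-(3,5-dihydroxyphenyl)-4-hydroxy-2,3-dihydrobenzofuran-6-yl]-4-hydroxy-2-(4-hydroxyphenyl)-2,3-dihydrobenzofuran-6-yl trifluoromethanesulfonate | O=S(=O)(Oc1cc(O)c2c(c1)O[C@H](c1ccc(O)cc1)[C@H]2c1cc(O)c2c(c1)O[C@H](c1ccc(O)cc1O)[C@H]2c1cc(O)cc(O)c1)C(F)(F)F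
F7 | step 16 | heptaacetate of F6 | O=S(=O)(Oc1cc(OC(C)=O)c2c(c1)O[C@H](c1ccc(OC(C)=O)cc1)[C@H]2c1cc(OC(C)=O)c2c(c1)O[C@H](c1ccc(OC(C)=O)cc1OC(C)=O)[C@H]2c1cc(OC(C)=O)cc(OC(C)=O)c1)C(F)(F)F
F8 | step 16 | octaacetate of 25 | CC(=O)Oc1ccc(/C=C/c2cc(OC(C)=O)c3c(c2)O[C@H](c2ccc(OC(C)=O)cc2)[C@H]3c2cc(OC(C)=O)c3c(c2)O[C@H](c2ccc(OC(C)=O)cc2OC(C)=O)[C@H]3c2cc(OC(C)=O)cc(OC(C)=O)c2)cc1
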